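**Retrosynthetic overview**

1. Key step, last bond C12–C13: a nickel-mediated decarboxylative radical alkenylation joins decalin acid 11 to (Z)-iodoalkene 24, which already carries the docosanoate and the free C16 hydroxyl; no protecting group is used and the alkene geometry comes in with 24.
2. C9–C11: an iron-hydride hydrogen-atom-transfer (MHAT) Giese addition of exocyclic alkene 8 to methyl acrylate sets the C9 quaternary centre opposite the axial C19 methyl.
3. Rings: ring B is 3-methylcyclohex-2-en-1-one (C5 set by copper-catalysed asymmetric conjugate alkenylation); ring A is closed second by intramolecular enolate alkylation; C8 and C10 are set by equilibration.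
4. Iodoalkene 24 comes from hydroxyl-directed trans-hydrostannation/iodination of the docosanoate monoester of but-2-yne-1,4-diol; docosanoic acid is built from 1-bromoheptane, two 1,6-dibromohexane units and oxetan-2-one.

Assumption: the acyl group is docosanoyl (22 carbons); positions are cited in clerodane numbering (decalin C1–C10, methyls C17–C20, side chain C11–C16); the ligand enantiomer in step 1 is the one that gives (3R)-4 (sense assigned by analogy).

**Route**

Step 1
Reactants: 1 5-chloropent-1-yne; 2 3-methylcyclohex-2-en-1-one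
Product: 4 (3R)-3-(5-chloropent-1-en-2-yl)-3-methylcyclohexan-1-one, via alkenylalane 3 (not isolated)
Conditions: 1 (1.5 equiv), i-Bu2AlH (1.5 equiv), NiCl2(dppp) (3 mol%), THF, 0 to 22 °C; then 2 (1.0 equiv), copper thiophene-2-carboxylate (C5H3CuO2S, 10 mol%), N,N-bis[(1S)-1-(naphthalen-2-yl)ethyl]-P,P-diphenylphosphinous amide (11 mol%), THF/Et2O, −30 °C; aq. NH4Cl
Reagents that add atoms: none
Why: Nickel-catalysed α-selective hydroalumination puts aluminium on the internal alkyne carbon, and copper-catalysed asymmetric conjugate addition of this alkenylalane to the β-methyl enone creates the C5 quaternary stereocentre under ligand control (R); the alkyl chloride is inert.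

Step 2
Reactants: 4 (3R)-3-(5-chloropent-1-en-2-yl)-3-methylcyclohexan-1-one
Product: 6 (2R,4aR,8aS)-2,4a-dimethyl-5-methylideneoctahydronaphthalen-1(2H)-one, via methylated chloroketone 5 (not isolated)
Conditions: LiN(i-Pr)2 (1.05 equiv), THF, −78 °C; MeI (1.05 equiv), −78 to 0 °C; then t-BuOK (3 equiv), t-BuOH/THF, 0 to 45 °C
Reagents that add atoms: iodomethane (MeI), CI
Why: Kinetic enolate methylation at the CH2 remote from the quaternary carbon installs C17, then equilibrating t-BuOK lets only the C10 enolate close ring A by 6-exo-tet intramolecular enolate alkylation and epimerises C8 and C10 to the thermodynamically favoured trans-fused ketone with equatorial methyl (estimated about 4:1 trans:cis).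

Step 3
Reactants: 6 (2R,4aR,8aS)-2,4a-dimethyl-5-methylideneoctahydronaphthalen-1(2H)-one
Product: 7 (2R,4aR,8aS)-2,4a,5-trimethyl-3,4,4a,7,8,8a-hexahydronaphthalen-1(2H)-one
Conditions: RhCl3·3H2O (5 mol%), EtOH, 78 °C; chromatography (minor cis-fused ketone re-equilibrated with NaOMe/MeOH and recycled)
Reagents that add atoms: none
Why: Rhodium-hydride alkene isomerisation moves the exocyclic double bond to the only endocyclic position open to it (C3=C4, since C5 is quaternary) to give the more stable trisubstituted alkene; C8 and C10 stay at their thermodynamic configuration.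

Step 4
Reactants: 7 (2R,4aR,8aS)-2,4a,5-trimethyl-3,4,4a,7,8,8a-hexahydronaphthalen-1(2H)-one
Product: 8 (2R,4aR,8aR)-2,4a,5-trimethyl-1-methylidene-1,2,3,4,4a,7,8,8a-octahydronaphthalene
Conditions: Cp2TiMe2 (2.5 equiv), toluene, 75 °C, dark
Reagents that add atoms: dimethyltitanocene (Cp2TiMe2), C[Ti](C)(C1C=CC=C1)C1C=CC=C1
Why: Petasis methylenation: the neutral titanium methylidene olefinates the hindered, enolisable ketone without base, so the α-stereocentres C8 and C10 are not epimerised.

Step 5
Reactants: 8 (2R,4aR,8aR)-2,4a,5-trimethyl-1-methylidene-1,2,3,4,4a,7,8,8a-octahydronaphthalene; 9 methyl acrylate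
Product: 10 methyl 3-[(1S,2R,4aR,8aR)-1,2,4a,5-tetramethyl-1,2,3,4,4a,7,8,8a-octahydronaphthalen-1-yl]propanoate
Conditions: Fe(acac)3 (30 mol%), PhSiH3 (2.5 equiv), 9 (3 equiv), EtOH/ethylene glycol 5:1, 60 °C
Reagents that add atoms: none
Why: MHAT-initiated Giese reaction (iron-hydride reductive olefin coupling): Markovnikov hydrogen-atom transfer to the 1,1-disubstituted alkene, which reacts faster than the trisubstituted ring A alkene, gives the tertiary C9 radical; it adds to the acrylate on the equatorial face away from the axial C19 methyl, so C11 is equatorial and the new C20 methyl axial (9S).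

Step 6
Reactants: 10 methyl 3-[(1S,2R,4aR,8aR)-1,2,4a,5-tetramethyl-1,2,3,4,4a,7,8,8a-octahydronaphthalen-1-yl]propanoate
Product: 11 3-[(1S,2R,4aR,8aR)-1,2,4a,5-tetramethyl-1,2,3,4,4a,7,8,8a-octahydronaphthalen-1-yl]propanoic acid
Conditions: LiOH·H2O (3 equiv), THF/MeOH/H2O, 40 °C; then 1 M HCl
Reagents that add atoms: lithium hydroxide (LiOH), [Li+].[OH-]
Why: Saponification of an unhindered methyl ester; no stereocentre is touched.

Step 7
Reactants: 12 1-bromoheptane; 13 1,6-dibromohexane
Product: 15 1-bromotridecane, via heptylmagnesium bromide 14 (not isolated)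
Conditions: Mg, THF, 40 °C; then added to 13 (3 equiv), Li2CuCl4 (3 mol%), THF, −10 to 20 °C
Reagents that add atoms: none
Why: Copper-catalysed Grignard–alkyl bromide coupling (Kochi–Tamura type); the excess dibromide makes the mono-coupled bromide the main product.

Step 8
Reactants: 15 1-bromotridecane; 13 1,6-dibromohexane
Product: 17 1-bromononadecane, via tridecylmagnesium bromide 16 (not isolated)
Conditions: Mg, THF, 45 °C; then added to 13 (3 equiv), Li2CuCl4 (3 mol%), THF, −10 to 20 °C
Reagents that add atoms: none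
Why: Second copper-catalysed Grignard–alkyl bromide coupling (Kochi–Tamura type), again with excess dibromide for mono-coupling.

Step 9
Reactants: 17 1-bromononadecane; 18 oxetan-2-one
Product: 20 docosanoic acid, via nonadecylmagnesium bromide 19 (not isolated)
Conditions: Mg, THF, 45 °C; then 18 (1.0 equiv), CuBr·SMe2 (5 mol%), THF/Me2S, −30 to 0 °C; then 1 M HCl
Reagents that add atoms: none
Why: Copper-catalysed ring opening of the β-lactone by the Grignard reagent at the CH2–O carbon gives the acid lengthened by three carbons.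

Step 10
Reactants: 20 docosanoic acid; 21 but-2-yne-1,4-diol
Product: 22 4-hydroxybut-2-yn-1-yl docosanoate
Conditions: 21 (5 equiv), DCC (1.1 equiv), DMAP (10 mol%), THF, 23 °C
Reagents that add atoms: none
Why: Steglich esterification; the five-fold excess of the symmetric diol makes the monoester the main product.

Step 11
Reactants: 22 4-hydroxybut-2-yn-1-yl docosanoate
Product: 24 (2Z)-4-hydroxy-3-iodobut-2-en-1-yl docosanoate, via alkenylstannane 23 (not isolated)
Conditions: [Cp*RuCl]4 (2.5 mol%), Bu3SnH (1.1 equiv), CH2Cl2, 23 °C; then I2 (1.2 equiv), 0 °C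
Reagents that add atoms: iodine (I2), II
Why: Hydroxyl-directed ruthenium-catalysed trans-hydrostannation delivers tin to the alkyne carbon next to the free CH2OH and H anti to it; iododestannylation with retention then leaves iodine cis to the acyloxymethyl group (Z).

Step 12
Reactants: 11 3-[(1S,2R,4aR,8aR)-1,2,4a,5-tetramethyl-1,2,3,4,4a,7,8,8a-octahydronaphthalen-1-yl]propanoic acid; 24 (2Z)-4-hydroxy-3-iodobut-2-en-1-yl docosanoate
Product: 26 (2E)-4-hydroxy-3-{2-[(1S,2R,4aR,8aR)-1,2,4a,5-tetramethyl-1,2,3,4,4a,7,8,8a-octahydronaphthalen-1-yl]ethyl}but-2-en-1-yl docosanoate, via phthalimidoyl ester 25 (not isolated)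
Conditions: N-hydroxyphthalimide (1.1 equiv), N,N'-diisopropylcarbodiimide (1.1 equiv), CH2Cl2, 23 °C (no DMAP); filter, concentrate; then 24 (1.3 equiv), NiBr2·glyme (10 mol%), 4,4'-di-tert-butyl-2,2'-bipyridine (15 mol%), Zn (2.5 equiv), DMA, 23 °C
Reagents that add atoms: none
Why: Proposed new method: zinc-reduced low-valent nickel inserts into the C–I bond of 24 while single-electron reduction of 25 releases CO2 and phthalimide anion to give the primary C12 radical, which the alkenylnickel species captures before reductive elimination forges C12–C13 with retention of the alkene geometry of 24 (E in the product by rank change) and no new stereocentre; the free hydroxyl and both esters are spectators; the closest known reactions are nickel-catalysed reductive cross-electrophile couplings of N-hydroxyphthalimide esters with aryl halides and of alkyl halides with alkenyl halides, and the decarboxylative alkenylation of such esters with alkenylzinc reagents.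

**Compound list**

1 | 5-chloropent-1-yne | C#CCCCCl | starting material
2 | 3-methylcyclohex-2-en-1-one | CC1=CC(=O)CCC1 | starting material
3 | (5-chloropent-1-en-2-yl)bis(2-methylpropyl)alumane | C=C(CCCCl)[Al](CC(C)C)CC(C)C | intermediate
4 | (3R)-3-(5-chloropent-1-en-2-yl)-3-methylcyclohexan-1-one | O=C1CCC[C@@](C)(C(=C)CCCCl)C1 | intermediate
5 | (3R)-3-(5-chloropent-1-en-2-yl)-3,6-dimethylcyclohexan-1-one (C6 epimers) | O=C1C(C)CC[C@@](C)(C(=C)CCCCl)C1 | intermediate
6 | (2R,4aR,8aS)-2,4a-dimethyl-5-methylideneoctahydronaphthalen-1(2H)-one | O=C1[C@H](C)CC[C@@]2(C)C(=C)CCC[C@H]12 | intermediate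
7 | (2R,4aR,8aS)-2,4a,5-trimethyl-3,4,4a,7,8,8a-hexahydronaphthalen-1(2H)-one | O=C1[C@H](C)CC[C@@]2(C)C(C)=CCC[C@H]12 | intermediate
8 | (2R,4aR,8aR)-2,4a,5-trimethyl-1-methylidene-1,2,3,4,4a,7,8,8a-octahydronaphthalene | C=C1[C@H](C)CC[C@@]2(C)C(C)=CCC[C@H]12 | intermediate
9 | methyl acrylate (methyl prop-2-enoate) | C=CC(=O)OC | starting material
10 | methyl 3-[(1S,2R,4aR,8aR)-1,2,4a,5-tetramethyl-1,2,3,4,4a,7,8,8a-octahydronaphthalen-1-yl]propanoate | COC(=O)CC[C@@]1(C)[C@H](C)CC[C@@]2(C)C(C)=CCC[C@H]12 | intermediate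
11 | 3-[(1S,2R,4aR,8aR)-1,2,4a,5-tetramethyl-1,2,3,4,4a,7,8,8a-octahydronaphthalen-1-yl]propanoic acid | OC(=O)CC[C@@]1(C)[C@H](C)CC[C@@]2(C)C(C)=CCC[C@H]12 | intermediate
12 | 1-bromoheptane | CCCCCCCBr | starting material
13 | 1,6-dibromohexane | BrCCCCCCBr | starting material
14 | heptylmagnesium bromide | CCCCCCC[Mg]Br | intermediate
15 | 1-bromotridecane | CCCCCCCCCCCCCBr | intermediate
16 | tridecylmagnesium bromide | CCCCCCCCCCCCC[Mg]Br | intermediate
17 | 1-bromononadecane | CCCCCCCCCCCCCCCCCCCBr | intermediate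
18 | oxetan-2-one (β-propiolactone) | O=C1CCO1 | starting material
19 | nonadecylmagnesium bromide | CCCCCCCCCCCCCCCCCCC[Mg]Br | intermediate
20 | docosanoic acid | CCCCCCCCCCCCCCCCCCCCCC(=O)O | intermediate
21 | but-2-yne-1,4-diol | OCC#CCO | starting material
22 | 4-hydroxybut-2-yn-1-yl docosanoate | CCCCCCCCCCCCCCCCCCCCCC(=O)OCC#CCO | intermediate
23 | (2Z)-4-hydroxy-3-(tributylstannyl)but-2-en-1-yl docosanoate | CCCCCCCCCCCCCCCCCCCCCC(=O)OC/C=C(/CO)[Sn](CCCC)(CCCC)CCCC | intermediate
24 | (2Z)-4-hydroxy-3-iodobut-2-en-1-yl docosanoate | CCCCCCCCCCCCCCCCCCCCCC(=O)OC/C=C(/CO)I | intermediate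
25 | 1,3-dioxo-1,3-dihydro-2H-isoindol-2-yl 3-[(1S,2R,4aR,8aR)-1,2,4a,5-tetramethyl-1,2,3,4,4a,7,8,8a-octahydronaphthalen-1-yl]propanoate | O=C(CC[C@@]1(C)[C@H](C)CC[C@@]2(C)C(C)=CCC[C@H]12)ON3C(=O)c4ccccc4C3=O | intermediate
26 | (2E)-4-hydroxy-3-{2-[(1S,2R,4aR,8aR)-1,2,4a,5-tetramethyl-1,2,3,4,4a,7,8,8a-octahydronaphthalen-1-yl]ethyl}but-2-en-1-yl docosanoate | CCCCCCCCCCCCCCCCCCCCCC(=O)OC/C=C(/CO)CC[C@@]1(C)[C@H](C)CC[C@@]2(C)C(C)=CCC[C@H]12 | target

**Step count and risks**

Total steps: 12. Longest linear sequence: 7 steps (steps 1–6, then 12); the side-chain branch (steps 7–11, then 12) is 6 steps.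

Step 12 is the most likely to fail. The redox-active ester can acylate the free alcohol of 24, nickel can ionise the allylic ester, and the alkene geometry can erode on nickel. The fallback sets out from 24 (with 25 made from 11 as before) and comes back at 26. It replaces the two-electrophile reductive union by a nucleophile–electrophile coupling with the hydroxyl masked. Silylation (TBSCl, imidazole) gives (2Z)-4-[(tert-butyldimethylsilyl)oxy]-3-iodobut-2-en-1-yl docosanoate F1. Iodine–magnesium exchange with i-PrMgCl·LiCl at −40 °C gives chloro[(2Z)-1-[(tert-butyldimethylsilyl)oxy]-4-(docosanoyloxy)but-2-en-2-yl]magnesium F2, and ZnCl2 converts it into chloro[(2Z)-1-[(tert-butyldimethylsilyl)oxy]-4-(docosanoyloxy)but-2-en-2-yl]zinc F3. Nickel-catalysed decarboxylative coupling of F3 with 25 (NiCl2·glyme, 2,2'-bipyridine, THF/DMF) gives (2E)-4-[(tert-butyldimethylsilyl)oxy]-3-{2-[(1S,2R,4aR,8aR)-1,2,4a,5-tetramethyl-1,2,3,4,4a,7,8,8a-octahydronaphthalen-1-yl]ethyl}but-2-en-1-yl docosanoate F4, and HF·pyridine frees 26.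

Step 5 is second. Hydrogen-atom transfer may also engage the ring A alkene, and the hindered C9 radical may be reduced instead of adding. The fallback sets out from 7 and comes back at 10. It makes the same radical from a tertiary alcohol derivative under photoredox conditions, so no alkene has to be discriminated. MeLi/CeCl3 (THF, −78 °C) gives (1R,2R,4aR,8aS)-1,2,4a,5-tetramethyl-1,2,3,4,4a,7,8,8a-octahydronaphthalen-1-ol F5. Methyl chlorooxoacetate (Et3N, DMAP) gives methyl (1R,2R,4aR,8aS)-1,2,4a,5-tetramethyl-1,2,3,4,4a,7,8,8a-octahydronaphthalen-1-yl oxalate F6, and aqueous CsOH gives caesium (1R,2R,4aR,8aS)-1,2,4a,5-tetramethyl-1,2,3,4,4a,7,8,8a-octahydronaphthalen-1-yl oxalate F7. Irradiation with blue light in the presence of Ir[dF(CF3)ppy]2(dtbbpy)PF6, 9 and water (DME/DMF, 60 °C) then gives 10 with the same facial preference.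

Step 1 is third. The α/β ratio of the hydroalumination, nickel carried into the copper step and the enantioselectivity with this alkenylalane are all uncertain. The fallback sets out from 1 and comes back at 4. It fixes the position of the metal through a carbon–bromine bond instead of a hydrometalation. Bromoboration with B-bromo-9-borabicyclo[3.3.1]nonane followed by acetic acid gives 2-bromo-5-chloropent-1-ene F8. t-BuLi (Et2O, −78 °C) gives (5-chloropent-1-en-2-yl)lithium F9, and Me2AlCl gives (5-chloropent-1-en-2-yl)dimethylalumane F10. Conjugate addition of F10 to 2 with the copper catalyst of step 1 gives 4.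

Further compounds
F1 | step 12 | (2Z)-4-[(tert-butyldimethylsilyl)oxy]-3-iodobut-2-en-1-yl docosanoate | CCCCCCCCCCCCCCCCCCCCCC(=O)OC/C=C(/CO[Si](C)(C)C(C)(C)C)I
F2 | step 12 | chloro[(2Z)-1-[(tert-butyldimethylsilyl)oxy]-4-(docosanoyloxy)but-2-en-2-yl]magnesium | CCCCCCCCCCCCCCCCCCCCCC(=O)OC/C=C(/CO[Si](C)(C)C(C)(C)C)[Mg]Cl
F3 | step 12 | chloro[(2Z)-1-[(tert-butyldimethylsilyl)oxy]-4-(docosanoyloxy)but-2-en-2-yl]zinc | CCCCCCCCCCCCCCCCCCCCCC(=O)OC/C=C(/CO[Si](C)(C)C(C)(C)C)[Zn]Cl
F4 | step 12 | (2E)-4-[(tert-butyldimethylsilyl)oxy]-3-{2-[(1S,2R,4aR,8aR)-1,2,4a,5-tetramethyl-1,2,3,4,4a,7,8,8a-octahydronaphthalen-1-yl]ethyl}but-2-en-1-yl docosanoate | CCCCCCCCCCCCCCCCCCCCCC(=O)OC/C=C(/CO[Si](C)(C)C(C)(C)C)CC[C@@]1(C)[C@H](C)CC[C@@]2(C)C(C)=CCC[C@H]12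
F5 | step 5 | (1R,2R,4aR,8aS)-1,2,4a,5-tetramethyl-1,2,3,4,4a,7,8,8a-octahydronaphthalen-1-ol | C[C@@]1(O)[C@H](C)CC[C@@]2(C)C(C)=CCC[C@H]12
F6 | step 5 | methyl (1R,2R,4aR,8aS)-1,2,4a,5-tetramethyl-1,2,3,4,4a,7,8,8a-octahydronaphthalen-1-yl oxalate | C[C@@]1(OC(=O)C(=O)OC)[C@H](C)CC[C@@]2(C)C(C)=CCC[C@H]12
F7 | step 5 | caesium (1R,2R,4aR,8aS)-1,2,4a,5-tetramethyl-1,2,3,4,4a,7,8,8a-octahydronaphthalen-1-yl oxalate | C[C@@]1(OC(=O)C([O-])=O)[C@H](C)CC[C@@]2(C)C(C)=CCC[C@H]12.[Cs+]
F8 | step 1 | 2-bromo-5-chloropent-1-ene | C=C(Br)CCCCl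
F9 | step 1 | (5-chloropent-1-en-2-yl)lithium | [Li]C(=C)CCCCl
F10 | step 1 | (5-chloropent-1-en-2-yl)dimethylalumane | C=C(CCCCl)[Al](C)C
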